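# Proposed synthesis of CNP0161524.1, (2S)-5,7-dihydroxy-2-{4-hydroxy-3-[(2E)-7-hydroxy-3,7-dimethyloct-2-en-1-yl]phenyl}chroman-4-one (23)

## Analysis of the target

Compound 23 is a (2S)-flavanone: a chroman-4-one (aromatic ring A fused to the oxygen heterocycle, ring C) with the ring B aryl group at C2. It carries hydroxyls at C5, C7 and C4' and a (2E)-7-hydroxy-3,7-dimethyloct-2-enyl chain at C3'. C2 is the only stereocentre, benzylic and bound to O1, so its configuration cannot be relayed from another centre and has to come from a catalyst. C2 lies β to the C4 ketone, so base opens ring C by a retro-oxa-Michael reaction to the achiral chalcone; once the ketone exists, basic conditions must be avoided. The side chain is the second weak point: its trisubstituted E-alkene sits ortho to the C4' phenol and cyclises onto it under strong acid, the tertiary alcohol ionises under the same conditions, and hydrogenation is excluded. The difficulty is therefore to set C2 with absolute control, keep it through ring formation, and unmask a ketone, three phenols and a tertiary alcohol without base, strong acid or hydrogen. The feature the route rests on is that O1 joins the stereocentre C2 to the aromatic carbon C8a of ring A. Cutting O1–C8a turns ring C into an open-chain benzylic carbinol whose C–O bond is already in place, so ring closure at the aryl–oxygen bond cannot touch the configuration.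

## Retrosynthetic reasoning

**From 23 to 22 and 21.** No skeletal bond is cut here. The phenols and the tertiary alcohol of 23 are unmasked in one acidic operation from the tris(methoxymethyl) ether and triethylsilyl ether 22, and the C4 ketone of 22 is taken back to the carbinol of flavan-4-ol 21. The step down in oxidation level means that the compound facing the basic ring closure is a plain alcohol: it has no carbonyl group, so it cannot suffer retro-aldol cleavage or β-elimination of the C2 oxygen. The forward oxidation has to be neutral so that C2 of 22 never meets base.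

**From 21 to 20 (the central cut).** The O1–C8a bond of 21 is cut. This gives diol 20, in which the carbon that becomes C8a carries bromine and the future O1 is the hydroxyl of the (S)-configured benzylic carbinol. Cutting here, and not at O1–C2 or at a C–C bond of ring C, means that the stereocentre is a finished C–O bond before the ring exists. The forward reaction has to join the C3 oxygen of 20 to the brominated carbon in a six-membered ring and leave the C1 hydroxyl alone.

**From 20 to 19, 18 and 17.** The C1 carbinol of 20 comes from ketone 19 by a reduction that needs no selectivity. The C3 carbinol of 19 is traced to the β-carbon of the trans-epoxy ketone 18 by reductive removal of the α-oxygen, and 18 to the E-enone 17. This places the creation of the only stereocentre on a planar enone, where a catalyst chooses the face and the sense of induction can be predicted. The forward steps must deliver the (2S,3R)-epoxide and then break only the Cα–O bond.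

**From 17 to 3 and 16.** The Cα=Cβ bond of 17 is cut by a retro-aldol condensation into methyl ketone 3 and aldehyde 16. The two fragments are of similar size and each holds one aromatic ring, so the route is convergent. Both carry only base-stable groups, as the forward condensation requires.

**From 3 to 2 and 1.** Removal of the two ether groups leads to dihydroxy ketone 2, and cutting the aryl–acetyl bond gives bromoresorcinol 1. In 1 the bromine already stands meta to both oxygens, which is the relation of C8a to the C5 and C7 oxygens. The forward acylation has to enter next to bromine and para to one hydroxyl.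

**From 16 to 11 and 9, and on to 10 and 4.** The bond between C3' and the side-chain CH2 is cut to give aryl bromide 11, the ether of phenol 10, and allylic bromide 9. The bromine of 10 marks C3'. Bromide 9 is traced through alcohol 8, silyl ether acetate 7 and hydroxy acetate 6 to geranyl acetate 4, whose remote alkene is hydrated. The chain is attached this early so that the organometallic coupling is done on a simple arene, before the stereocentre and the base-sensitive heterocycle exist.

## Alternatives that were turned down

**Alternative 1:** Rings A and C would be built by enzymes. The disconnection removes the four ring A bonds C4–C4a, C5–C6, C7–C8 and C4a–C8a together with O1–C2. In the forward sense two ligases turn a brominated phenylpropanoid acid and a three-carbon diacid into their thioesters, a chalcone synthase chains three extender units onto the starter and folds the product into ring A, and a chalcone isomerase closes ring C. This would give (2S)-3'-bromonaringenin A1 in one pot.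

- For it: it is by far the shortest way to the ring system, needs no protecting groups, and the isomerase sets C2 with a selectivity that a small-molecule catalyst is unlikely to match. On these points it is stronger than the chosen route.
- Against it: the starter carries a bulky bromine next to its hydroxyl, outside the natural substrate range of the synthase, so derailment to truncated lactones is to be expected; cofactors are consumed stoichiometrically unless regenerated.
- Decisive point: A1 still lacks the ten-carbon chain. Joining it at C3' means cross-coupling an aryl bromide ortho to a free phenol on an unprotected flavanone whose C2 racemises by ring opening under the basic coupling conditions, or re-protection, which gives back the steps saved.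
- Comparison: the chosen route is longer, but it places the chain on a simple arene (compound 16) before C2 exists and uses only reactions whose scope covers the substrates.

**Alternative 2:** Ring C would be closed at C4–C4a by intramolecular Friedel–Crafts acylation. The acid (3S)-3-(4-acetoxy-3-bromophenyl)-3-[3,5-bis(benzyloxy)phenoxy]propanoic acid A2 would be activated as a mixed anhydride with a perfluorinated anhydride and would acylate the position ortho to the ether oxygen, giving (2S)-4'-acetoxy-5,7-bis(benzyloxy)-3'-bromoflavanone A3.

- For it: the ring attacked is a phloroglucinol triether, among the best arenes for acylation; its two ortho positions are equivalent; no metal is needed; the ketone arrives directly, which saves the reduction and oxidation pair of the chosen route. As a ring closure it is at least as reliable as the copper step.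
- Against it: the stereocentre of A2 is a benzylic aryl ether β to an activated carboxyl group. In the strongly acidic medium it can ionise or lose the phenoxide by retro-oxa-Michael reaction, and the acetoxy group chosen to damp this only partly helps. Making A2 as a single enantiomer needs its own C–O bond formation with inversion at a benzylic carbinol.
- Side chain: the alkene and tertiary oxygen of the chain cannot be present during the acylation, so the chain must be coupled to the bromide of A3, a base-sensitive flavanone. The benzyl ethers then have to be removed without hydrogen, which calls for Lewis acids that endanger the chain.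
- Comparison: the chosen route forms O1–C8a under base, where the carbinol cannot ionise, and carries the complete chain from the aldehyde stage.

**Alternative 3:** C3–C4 and O1–C2 would be formed at once by a formal [4+2] cycloaddition. Under a confined chiral Brønsted acid the ring A ortho-hydroxy aldehyde and an orthoformate give a 4-methoxy ortho-quinone methide (an oxocarbenium ion), which adds the ring B styrene to give (2S)-3'-bromo-4-methoxy-5,7,4'-tris(tert-butyldimethylsilyloxy)flavan A4.

- For it: two bonds, the ring and the stereocentre come from one catalytic step on two simple partners, and C4 arrives oxygenated. In convergence and bond economy it is stronger than the chosen route.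
- Against it: the cationic intermediate is stabilised by two silyloxy donors and is therefore less electrophilic. The para-silyloxystyrene can add stepwise through a benzylic cation, which loosens face control, and it polymerises readily under strong acid. The aryl silyl ethers are exposed to that acid as well.
- Further steps: the C4 methyl ether of A4 must still be converted into the ketone, and the chain must come late through the bromide; if it is placed on the styrene instead, its alkene meets the acid catalyst. The confined acids are costly and take several steps to make.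
- Comparison: the chosen route separates the tasks. The stereocentre comes from a well-understood epoxidation of enone 17, and the ring closure of 20 cannot alter it.

Key step: step 13

## Remarks on the chemistry and shorthand

- Remark: C-acetylation of 1 is taken to occur at C4 (para to one hydroxyl, ortho to bromine), the position attacked in 5-substituted resorcinols.
- Remark: poly-L-leucine is known to give (2R,3S)-epoxides from chalcones; the (2S,3R)-epoxide is needed here, so poly-D-leucine is used.
- Ar1 = 2-bromo-4,6-bis(methoxymethoxy)phenyl (ring A).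
- Ar2 = 3-[(2E)-3,7-dimethyl-7-(triethylsilyloxy)oct-2-en-1-yl]-4-(methoxymethoxy)phenyl (ring B with the protected chain).

## Route

Step 1
Reactants: 1 5-bromoresorcinol
Product: 2 1-(2-bromo-4,6-dihydroxyphenyl)ethan-1-one
Conditions: AcOH, BF3·OEt2, 90 °C; then aq NaOAc
Reagents that add atoms: acetic acid, CC(=O)O
Why: Friedel–Crafts C-acylation; the ring should be attacked at C4, para to one hydroxyl and ortho to the other, while the crowded C2 between the two hydroxyls is avoided. Chelation of the product ketone to boron should stop a second acylation.

Step 2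
Reactants: 2 1-(2-bromo-4,6-dihydroxyphenyl)ethan-1-one
Product: 3 1-[2-bromo-4,6-bis(methoxymethoxy)phenyl]ethan-1-one
Conditions: MOMCl, i-Pr2NEt, CH2Cl2, 0 → 40 °C
Reagents that add atoms: chloromethyl methyl ether (MOMCl), COCCl
Why: O-alkylation of both phenols; excess reagent and gentle warming are used because the hydroxyl next to the acetyl group is hydrogen-bonded. MOM ethers withstand every basic, reducing and organometallic step that follows and leave with acid at the end.

Step 3
Reactants: 4 geranyl acetate
Product: 6 (2E)-7-hydroxy-3,7-dimethyloct-2-en-1-yl acetate, via organomercurial acetate 5 (not isolated)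
Conditions: Hg(OAc)2, THF/H2O, rt; then NaBH4, aq NaOH, 0 °C
Reagents that add atoms: water, O
Why: Oxymercuration–demercuration; the electrophilic mercury salt should add to the electron-rich 6,7-alkene and not to the 2,3-alkene, which the allylic acetate deactivates. Water enters at the more substituted carbon and hydride replaces mercury, so the tertiary alcohol forms and the E-alkene is untouched.

Step 4
Reactants: 6 (2E)-7-hydroxy-3,7-dimethyloct-2-en-1-yl acetate
Product: 7 (2E)-3,7-dimethyl-7-(triethylsilyloxy)oct-2-en-1-yl acetate
Conditions: TESOTf, 2,6-lutidine, CH2Cl2, −78 → 0 °C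
Reagents that add atoms: triethylsilyl trifluoromethanesulfonate (TESOTf), CC[Si](CC)(CC)OS(=O)(=O)C(F)(F)F
Why: Silylation of a hindered tertiary alcohol needs the silyl triflate with a hindered pyridine base. The triethylsilyl ether masks the acidic hydroxyl for the organolithium step and is removed by the same acid that cleaves the MOM ethers.

Step 5
Reactants: 7 (2E)-3,7-dimethyl-7-(triethylsilyloxy)oct-2-en-1-yl acetate
Product: 8 (2E)-3,7-dimethyl-7-(triethylsilyloxy)oct-2-en-1-ol
Conditions: K2CO3 (cat.), MeOH, 0 °C → rt
Reagents that add atoms: none
Why: Base-catalysed methanolysis of the acetate; a tertiary triethylsilyl ether should not be attacked under these conditions.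

Step 6
Reactants: 8 (2E)-3,7-dimethyl-7-(triethylsilyloxy)oct-2-en-1-ol
Product: 9 (2E)-1-bromo-3,7-dimethyl-7-(triethylsilyloxy)oct-2-ene
Conditions: CBr4, PPh3, CH2Cl2, 0 °C
Reagents that add atoms: carbon tetrabromide, BrC(Br)(Br)Br
Why: Appel bromination; the primary allylic alcohol is activated on phosphorus and displaced by bromide at the primary carbon (SN2) under neutral conditions, so the E-geometry and the silyl ether should be kept.

Step 7
Reactants: 10 3-bromo-4-hydroxybenzaldehyde
Product: 11 3-bromo-4-(methoxymethoxy)benzaldehyde
Conditions: MOMCl, i-Pr2NEt, CH2Cl2, 0 °C → rt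
Reagents that add atoms: chloromethyl methyl ether (MOMCl), COCCl
Why: O-alkylation of an acidic phenol under amine base. The MOM oxygen later also stabilises the neighbouring aryllithium by chelation.

Step 8
Reactants: 11 3-bromo-4-(methoxymethoxy)benzaldehyde; 9 (2E)-1-bromo-3,7-dimethyl-7-(triethylsilyloxy)oct-2-ene
Product: 16 3-[(2E)-3,7-dimethyl-7-(triethylsilyloxy)oct-2-en-1-yl]-4-(methoxymethoxy)benzaldehyde, via lithium α-amino alkoxide 12 (not isolated), via aryllithium 13 (not isolated), via arylcopper 14 (not isolated), via coupled α-amino alkoxide 15 (not isolated)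
Conditions: 1-methylpiperazine, n-BuLi, THF, −20 °C, then 11; n-BuLi, −78 °C; CuBr·SMe2, −78 → −40 °C; 9, −78 → 0 °C; then H2O
Reagents that add atoms: none
Why: The aldehyde is masked in the flask as a lithium α-amino alkoxide, which is inert to n-BuLi at −78 °C, so bromine–lithium exchange gives the aryllithium next to the MOM ether. After transmetalation to copper, the aryl group should displace the primary allylic bromide by SN2, since attack at the far alkene carbon would create a quaternary centre; this forms the aryl–CH2 bond with the E-alkene intact, and water releases the aldehyde.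

Step 9
Reactants: 3 1-[2-bromo-4,6-bis(methoxymethoxy)phenyl]ethan-1-one; 16 3-[(2E)-3,7-dimethyl-7-(triethylsilyloxy)oct-2-en-1-yl]-4-(methoxymethoxy)benzaldehyde
Product: 17 (2E)-1-Ar1-3-Ar2-prop-2-en-1-one (chalcone)
Conditions: KOH, EtOH, 0 °C → rt
Reagents that add atoms: none
Why: Claisen–Schmidt condensation; the methyl ketone enolate adds to the non-enolisable aldehyde and E1cB dehydration should give the conjugated E-enone. The aryl bromide, the MOM ethers and the tertiary silyl ether are stable to ethanolic KOH.

Step 10
Reactants: 17 (2E)-1-Ar1-3-Ar2-prop-2-en-1-one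
Product: 18 (Ar1)[(2S,3R)-3-Ar2-oxiran-2-yl]methanone (trans-epoxy ketone)
Conditions: poly-D-leucine, urea–H2O2, DBU, THF, rt
Reagents that add atoms: urea–hydrogen peroxide, NC(N)=O.OO
Why: Julia–Colonna epoxidation; hydroperoxide adds to the β-carbon of the enone held by hydrogen bonds at the N-terminus of the helical polypeptide, and the enolate closes the trans-epoxide. The D-polymer should give the (2S,3R)-epoxide, whose C3 becomes C2 of the flavanone. The isolated trisubstituted alkene is not attacked by a nucleophilic oxidant.

Step 11
Reactants: 18 (Ar1)[(2S,3R)-3-Ar2-oxiran-2-yl]methanone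
Product: 19 (3S)-1-Ar1-3-Ar2-3-hydroxypropan-1-one
Conditions: SmI2, THF/MeOH, −90 °C
Reagents that add atoms: none
Why: Reductive opening of an α,β-epoxy ketone by SmI2 (divalent samarium); electron transfer to the carbonyl group and β-scission cleave only the Cα–O bond, and methanol protonates the resulting enolate. The Cβ–O bond is untouched, so the configuration is kept; the descriptor changes from R to S only because the priorities change. At −90 °C the aryl bromide should not be reduced.

Step 12
Reactants: 19 (3S)-1-Ar1-3-Ar2-3-hydroxypropan-1-one
Product: 20 (3S)-1-Ar1-3-Ar2-propane-1,3-diol (C1 epimer mixture)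
Conditions: NaBH4, MeOH/THF, 0 °C
Reagents that add atoms: none
Why: Hydride reduction of the aryl ketone; both C1 epimers are acceptable because C1 returns to the ketone in step 14. At the alcohol level, retro-aldol cleavage and dehydration cannot occur in the basic ring closure.

Step 13
Reactants: 20 (3S)-1-Ar1-3-Ar2-propane-1,3-diol (C1 epimer mixture)
Product: 21 (2S)-2-Ar2-5,7-bis(methoxymethoxy)chroman-4-ol (flavan-4-ol, C4 epimer mixture)
Conditions: CuI (10 mol %), 3,4,7,8-tetramethyl-1,10-phenanthroline (20 mol %), Cs2CO3, toluene, 110 °C, argon
Reagents that add atoms: none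
Why: Cs2CO3 deprotonates the C3 carbinol and the ligated monovalent copper forms a copper alkoxide. Oxidative addition into the neighbouring C–Br bond gives an aryl alkoxide of trivalent copper in a seven-membered chelate, and C–O reductive elimination forms O1–C8a and returns monovalent copper. The closest known reaction type is the Ullmann-type intramolecular O-arylation of secondary alcohols by aryl bromides to chromans with CuI and phenanthroline ligands. Ring C closes as a six-membered ring, formally a 6-exo attack of oxygen on the sp2 carbon C8a. No stereocentre is created: the C3–O bond of 20 is never broken, so the (S) configuration passes into C2 of 21 with retention, and C4 stays an epimer mixture that step 14 erases. The selectivity needed is between the two secondary hydroxyls; the C1 hydroxyl could only close a four-membered ring, so only the C3 oxygen can eliminate productively, and the tertiary oxygen is silylated. Copper is preferred to palladium because a palladium alkoxide at C1 would undergo β-hydride elimination, and the bromine stands meta to both MOM ethers, so the C–Br carbon is not deactivated by resonance.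

Step 14
Reactants: 21 (2S)-2-Ar2-5,7-bis(methoxymethoxy)chroman-4-ol
Product: 22 (2S)-2-Ar2-5,7-bis(methoxymethoxy)chroman-4-one (protected flavanone)
Conditions: DMP (triacetoxy periodinane), NaHCO3, CH2Cl2, 0 °C → rt
Reagents that add atoms: none
Why: Periodinane oxidation of the secondary benzylic alcohol under buffered, non-basic conditions; both C4 epimers converge on one ketone. C2 is not opened without base and should keep its configuration.

Step 15
Reactants: 22 (2S)-2-Ar2-5,7-bis(methoxymethoxy)chroman-4-one
Product: 23 (2S)-5,7-dihydroxy-2-{4-hydroxy-3-[(2E)-7-hydroxy-3,7-dimethyloct-2-en-1-yl]phenyl}chroman-4-one (target)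
Conditions: dilute aq HCl, MeOH, rt → 40 °C
Reagents that add atoms: none
Why: Acid-catalysed acetal cleavage of the three aryl MOM ethers and solvolysis of the silyl ether in one operation. Dilute acid at moderate temperature is chosen so that C2, the trisubstituted alkene and the tertiary alcohol should survive.

## Compound list

1 | 5-bromoresorcinol (5-bromobenzene-1,3-diol) | Oc1cc(O)cc(Br)c1 | starting material
2 | 1-(2-bromo-4,6-dihydroxyphenyl)ethan-1-one | CC(=O)c1c(O)cc(O)cc1Br | intermediate
3 | 1-[2-bromo-4,6-bis(methoxymethoxy)phenyl]ethan-1-one | CC(=O)c1c(Br)cc(OCOC)cc1OCOC | intermediate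
4 | geranyl acetate, (2E)-3,7-dimethylocta-2,6-dien-1-yl acetate | CC(=O)OC/C=C(\C)CCC=C(C)C | starting material
5 | (2E)-6-(acetoxymercurio)-7-hydroxy-3,7-dimethyloct-2-en-1-yl acetate (racemic at C6, formed in the flask) | CC(=O)OC/C=C(\C)CCC([Hg]OC(C)=O)C(C)(C)O | intermediate
6 | (2E)-7-hydroxy-3,7-dimethyloct-2-en-1-yl acetate | CC(=O)OC/C=C(\C)CCCC(C)(C)O | intermediate
7 | (2E)-3,7-dimethyl-7-(triethylsilyloxy)oct-2-en-1-yl acetate | CC(=O)OC/C=C(\C)CCCC(C)(C)O[Si](CC)(CC)CC | intermediate
8 | (2E)-3,7-dimethyl-7-(triethylsilyloxy)oct-2-en-1-ol | OC/C=C(\C)CCCC(C)(C)O[Si](CC)(CC)CC | intermediate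
9 | (2E)-1-bromo-3,7-dimethyl-7-(triethylsilyloxy)oct-2-ene | BrC/C=C(\C)CCCC(C)(C)O[Si](CC)(CC)CC | intermediate
10 | 3-bromo-4-hydroxybenzaldehyde | O=Cc1ccc(O)c(Br)c1 | starting material
11 | 3-bromo-4-(methoxymethoxy)benzaldehyde | O=Cc1ccc(OCOC)c(Br)c1 | intermediate
12 | lithium [3-bromo-4-(methoxymethoxy)phenyl](4-methylpiperazin-1-yl)methanolate (formed in the flask) | [Li]OC(c1ccc(OCOC)c(Br)c1)N1CCN(C)CC1 | intermediate
13 | lithium [3-lithio-4-(methoxymethoxy)phenyl](4-methylpiperazin-1-yl)methanolate (formed in the flask) | [Li]OC(c1ccc(OCOC)c([Li])c1)N1CCN(C)CC1 | intermediate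
14 | lithium [3-cuprio-4-(methoxymethoxy)phenyl](4-methylpiperazin-1-yl)methanolate (arylcopper, formed in the flask) | [Li]OC(c1ccc(OCOC)c([Cu])c1)N1CCN(C)CC1 | intermediate
15 | lithium {3-[(2E)-3,7-dimethyl-7-(triethylsilyloxy)oct-2-en-1-yl]-4-(methoxymethoxy)phenyl}(4-methylpiperazin-1-yl)methanolate (formed in the flask) | C/C(=C\Cc1cc(C(O[Li])N2CCN(C)CC2)ccc1OCOC)CCCC(C)(C)O[Si](CC)(CC)CC | intermediate
16 | 3-[(2E)-3,7-dimethyl-7-(triethylsilyloxy)oct-2-en-1-yl]-4-(methoxymethoxy)benzaldehyde | C/C(=C\Cc1cc(C=O)ccc1OCOC)CCCC(C)(C)O[Si](CC)(CC)CC | intermediate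
17 | (2E)-1-[2-bromo-4,6-bis(methoxymethoxy)phenyl]-3-{3-[(2E)-3,7-dimethyl-7-(triethylsilyloxy)oct-2-en-1-yl]-4-(methoxymethoxy)phenyl}prop-2-en-1-one | C/C(=C\Cc1cc(/C=C/C(=O)c2c(Br)cc(OCOC)cc2OCOC)ccc1OCOC)CCCC(C)(C)O[Si](CC)(CC)CC | intermediate
18 | [2-bromo-4,6-bis(methoxymethoxy)phenyl][(2S,3R)-3-{3-[(2E)-3,7-dimethyl-7-(triethylsilyloxy)oct-2-en-1-yl]-4-(methoxymethoxy)phenyl}oxiran-2-yl]methanone | C/C(=C\Cc1cc([C@H]2O[C@@H]2C(=O)c3c(Br)cc(OCOC)cc3OCOC)ccc1OCOC)CCCC(C)(C)O[Si](CC)(CC)CC | intermediate
19 | (3S)-1-[2-bromo-4,6-bis(methoxymethoxy)phenyl]-3-{3-[(2E)-3,7-dimethyl-7-(triethylsilyloxy)oct-2-en-1-yl]-4-(methoxymethoxy)phenyl}-3-hydroxypropan-1-one | C/C(=C\Cc1cc([C@@H](O)CC(=O)c2c(Br)cc(OCOC)cc2OCOC)ccc1OCOC)CCCC(C)(C)O[Si](CC)(CC)CC | intermediate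
20 | (3S)-1-[2-bromo-4,6-bis(methoxymethoxy)phenyl]-3-{3-[(2E)-3,7-dimethyl-7-(triethylsilyloxy)oct-2-en-1-yl]-4-(methoxymethoxy)phenyl}propane-1,3-diol (C1 epimer mixture) | C/C(=C\Cc1cc([C@@H](O)CC(O)c2c(Br)cc(OCOC)cc2OCOC)ccc1OCOC)CCCC(C)(C)O[Si](CC)(CC)CC | intermediate
21 | (2S)-2-{3-[(2E)-3,7-dimethyl-7-(triethylsilyloxy)oct-2-en-1-yl]-4-(methoxymethoxy)phenyl}-5,7-bis(methoxymethoxy)chroman-4-ol (C4 epimer mixture) | C/C(=C\Cc1cc([C@@H]2CC(O)c3c(OCOC)cc(OCOC)cc3O2)ccc1OCOC)CCCC(C)(C)O[Si](CC)(CC)CC | intermediate
22 | (2S)-2-{3-[(2E)-3,7-dimethyl-7-(triethylsilyloxy)oct-2-en-1-yl]-4-(methoxymethoxy)phenyl}-5,7-bis(methoxymethoxy)chroman-4-one | C/C(=C\Cc1cc([C@@H]2CC(=O)c3c(OCOC)cc(OCOC)cc3O2)ccc1OCOC)CCCC(C)(C)O[Si](CC)(CC)CC | intermediate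
23 | (2S)-5,7-dihydroxy-2-{4-hydroxy-3-[(2E)-7-hydroxy-3,7-dimethyloct-2-en-1-yl]phenyl}chroman-4-one | C/C(=C\Cc1cc([C@@H]2CC(=O)c3c(O)cc(O)cc3O2)ccc1O)CCCC(C)(C)O | target

## Step count and least certain steps

Total step count: 15. Longest linear sequence: 12 steps, from geranyl acetate 4 through steps 3, 4, 5, 6, 8, 9, 10, 11, 12, 13, 14 and 15.

**Step 13 (key step).** The most likely failure is slow insertion of copper into the C–Br bond of an ortho-substituted ring at 110 °C. Loss of bromine by reduction, or oxidation of a benzylic carbinol through hydride transfer from a copper alkoxide, could then overtake ring closure. The C1 alkoxide may also hold the catalyst in a five-membered chelate that has no productive exit.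

The fallback closes ring C at O1–C2 instead, with inversion, in the mirror-image carbinol series. It sets out from chalcone 17 and comes back at flavanone 22. Chalcone 17 would be epoxidised with poly-L-leucine, urea–H2O2 and DBU to [2-bromo-4,6-bis(methoxymethoxy)phenyl][(2R,3S)-3-Ar2-oxiran-2-yl]methanone F1, and SmI2 would open it to (3R)-1-Ar1-3-Ar2-3-hydroxypropan-1-one F2. Miyaura borylation (Pd(dppf)Cl2, bis(pinacolato)diboron, KOAc, dioxane, 80 °C) would turn the bromide into the aryl pinacol boronate F3, and NaBO3·4H2O in THF/H2O would oxidise it to the phenol (3R)-3-Ar2-3-hydroxy-1-[2-hydroxy-4,6-bis(methoxymethoxy)phenyl]propan-1-one F4. Mitsunobu cyclisation (PPh3, diisopropyl azodicarboxylate, THF, 0 °C) would then displace the activated (R)-carbinol by the phenol oxygen with inversion and give the (2S)-flavanone 22 directly, so that steps 12 to 14 are not needed.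

**Step 10.** The most likely failure is poor facial selectivity together with a low rate. The aryl ketone of 17 is twisted out of conjugation by its two ortho substituents, and polypeptide catalysts are sensitive to substitution at that position.

The fallback replaces epoxidation and reductive opening by conjugate borylation and oxidation. It sets out from chalcone 17 and comes back at hydroxy ketone 19. CuCl, NaOt-Bu and a chiral ferrocenyl bisphosphine of the Josiphos type, in the antipode that leads to the (S)-product, with bis(pinacolato)diboron and MeOH in THF would add boron to the β-carbon and give (3S)-1-Ar1-3-Ar2-3-(4,4,5,5-tetramethyl-1,3,2-dioxaborolan-2-yl)propan-1-one F5. Oxidation with NaBO3·4H2O would replace boron by hydroxyl with retention and give 19. This also bypasses step 11, where electron transfer to the bromoaryl ketone is a smaller risk.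

**Step 8.** The most likely failure is incomplete bromine–lithium exchange or attack of n-BuLi on the masked aldehyde, followed by homocoupling of the allylic bromide or attack at its far alkene carbon during the allylation.

The fallback avoids organolithium reagents. It sets out from aryl bromide 11 and comes back at aldehyde 16. Miyaura borylation of 11 (Pd(dppf)Cl2, bis(pinacolato)diboron, KOAc, dioxane, 80 °C), which tolerates the free aldehyde, would give 4-(methoxymethoxy)-3-(4,4,5,5-tetramethyl-1,3,2-dioxaborolan-2-yl)benzaldehyde F6. Allyl–aryl Suzuki–Miyaura coupling of F6 with bromide 9 (Pd(PPh3)4, K2CO3, THF/H2O, 60 °C) should join the aryl group to the unsubstituted end of the allyl unit and give 16.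

**Step 15.** The most likely failure is acid-promoted reaction of the side chain before the last MOM group has left: addition of the freed C4' phenol across the protonated alkene to form a chroman ring, or ionisation of the tertiary alcohol with elimination or ether formation.

The fallback removes the groups in two non-protic stages. It sets out from 22 and comes back at 23. TMSOTf and 2,2'-bipyridyl in CH2Cl2 at 0 °C would convert the three aryl MOM ethers into the tris(trimethylsilyl) ether F7. Water in the same flask would hydrolyse it to (2S)-2-{3-[(2E)-3,7-dimethyl-7-(triethylsilyloxy)oct-2-en-1-yl]-4-hydroxyphenyl}-5,7-dihydroxychroman-4-one F8. HF·pyridine in THF at 0 °C would then remove the triethylsilyl group and give 23.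

## Further compounds

F1 | step 13 | [2-bromo-4,6-bis(methoxymethoxy)phenyl][(2R,3S)-3-{3-[(2E)-3,7-dimethyl-7-(triethylsilyloxy)oct-2-en-1-yl]-4-(methoxymethoxy)phenyl}oxiran-2-yl]methanone | C/C(=C\Cc1cc([C@@H]2O[C@H]2C(=O)c3c(Br)cc(OCOC)cc3OCOC)ccc1OCOC)CCCC(C)(C)O[Si](CC)(CC)CC
F2 | step 13 | (3R)-1-[2-bromo-4,6-bis(methoxymethoxy)phenyl]-3-{3-[(2E)-3,7-dimethyl-7-(triethylsilyloxy)oct-2-en-1-yl]-4-(methoxymethoxy)phenyl}-3-hydroxypropan-1-one | C/C(=C\Cc1cc([C@H](O)CC(=O)c2c(Br)cc(OCOC)cc2OCOC)ccc1OCOC)CCCC(C)(C)O[Si](CC)(CC)CC
F3 | step 13 | (3R)-1-[2,4-bis(methoxymethoxy)-6-(4,4,5,5-tetramethyl-1,3,2-dioxaborolan-2-yl)phenyl]-3-{3-[(2E)-3,7-dimethyl-7-(triethylsilyloxy)oct-2-en-1-yl]-4-(methoxymethoxy)phenyl}-3-hydroxypropan-1-one | C/C(=C\Cc1cc([C@H](O)CC(=O)c2c(B3OC(C)(C)C(C)(C)O3)cc(OCOC)cc2OCOC)ccc1OCOC)CCCC(C)(C)O[Si](CC)(CC)CC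
F4 | step 13 | (3R)-3-{3-[(2E)-3,7-dimethyl-7-(triethylsilyloxy)oct-2-en-1-yl]-4-(methoxymethoxy)phenyl}-3-hydroxy-1-[2-hydroxy-4,6-bis(methoxymethoxy)phenyl]propan-1-one | C/C(=C\Cc1cc([C@H](O)CC(=O)c2c(O)cc(OCOC)cc2OCOC)ccc1OCOC)CCCC(C)(C)O[Si](CC)(CC)CC
F5 | step 10 | (3S)-1-[2-bromo-4,6-bis(methoxymethoxy)phenyl]-3-{3-[(2E)-3,7-dimethyl-7-(triethylsilyloxy)oct-2-en-1-yl]-4-(methoxymethoxy)phenyl}-3-(4,4,5,5-tetramethyl-1,3,2-dioxaborolan-2-yl)propan-1-one | C/C(=C\Cc1cc([C@@H](B3OC(C)(C)C(C)(C)O3)CC(=O)c2c(Br)cc(OCOC)cc2OCOC)ccc1OCOC)CCCC(C)(C)O[Si](CC)(CC)CC
F6 | step 8 | 4-(methoxymethoxy)-3-(4,4,5,5-tetramethyl-1,3,2-dioxaborolan-2-yl)benzaldehyde | O=Cc1ccc(OCOC)c(B2OC(C)(C)C(C)(C)O2)c1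
F7 | step 15 | (2S)-2-{3-[(2E)-3,7-dimethyl-7-(triethylsilyloxy)oct-2-en-1-yl]-4-(trimethylsilyloxy)phenyl}-5,7-bis(trimethylsilyloxy)chroman-4-one | C/C(=C\Cc1cc([C@@H]2CC(=O)c3c(O[Si](C)(C)C)cc(O[Si](C)(C)C)cc3O2)ccc1O[Si](C)(C)C)CCCC(C)(C)O[Si](CC)(CC)CC
F8 | step 15 | (2S)-2-{3-[(2E)-3,7-dimethyl-7-(triethylsilyloxy)oct-2-en-1-yl]-4-hydroxyphenyl}-5,7-dihydroxychroman-4-one | C/C(=C\Cc1cc([C@@H]2CC(=O)c3c(O)cc(O)cc3O2)ccc1O)CCCC(C)(C)O[Si](CC)(CC)CC
A1 | alternative 1 | (2S)-3'-bromonaringenin | Oc1ccc(cc1Br)[C@@H]2CC(=O)c3c(O)cc(O)cc3O2
A2 | alternative 2 | (3S)-3-(4-acetoxy-3-bromophenyl)-3-[3,5-bis(benzyloxy)phenoxy]propanoic acid | Brc1cc([C@@H](Oc2cc(OCc3ccccc3)cc(OCc3ccccc3)c2)CC(=O)O)ccc1OC(C)=O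
A3 | alternative 2 | (2S)-4'-acetoxy-5,7-bis(benzyloxy)-3'-bromoflavanone | Brc1cc([C@@H]2CC(=O)c3c(OCc4ccccc4)cc(OCc4ccccc4)cc3O2)ccc1OC(C)=O
A4 | alternative 3 | (2S)-3'-bromo-4-methoxy-5,7,4'-tris(tert-butyldimethylsilyloxy)flavan (C4 configuration not defined) | Brc1cc([C@@H]2CC(OC)c3c(O[Si](C)(C)C(C)(C)C)cc(O[Si](C)(C)C(C)(C)C)cc3O2)ccc1O[Si](C)(C)C(C)(C)C
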